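At its last reading, after 25.0 h, the elm run has left 34.6 % left-handed substrate beside 48.8 % right-handed substrate, in percent of both together charged. The leftover has thus turned towards the unwanted hand, and the next plate must choose whether a temperature schedule deserves wells for the share of left-handed product.

all flasks: left-handed substrate 1.5 M; right-handed substrate 1.5 M
- oak: reagent 0.60 M; precatalyst 270 mM; temperature 75 °C; run made earlier
- ash: reagent 0.90 M; precatalyst 270 mM; temperature 95 °C; run made earlier
- elm: reagent 1.2 M; precatalyst 540 mM; temperature 75 °C; run made earlier
- delta: reagent 1.20 M; precatalyst 270 mM; temperature 80 °C; time 30 h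
- epsilon: reagent 1.20 M; precatalyst 270 mM; at 80 °C until 6.0 h, from then on at 110 °C; time 30 h
- theta: reagent 1.20 M; precatalyst 270 mM; temperature 110 °C; time 30 h

| run | time / h | left-handed product / % | right-handed product / % |
|---|---|---|---|
| oak | 6.00 | 0.4 | 0.6 |
| oak | 12.0 | 1.3 | 0.3 |
| oak | 20.0 | 3.9 | 0 |
| oak | 25.0 | 5.4 | 1.1 |
| ash | 1.33 | 1.2 | 0.6 |
| ash | 4.00 | 4.4 | 0.7 |
| ash | 8.00 | 8.1 | 0.4 |
| ash | 12.0 | 7.4 | 1.4 |
| elm | 3.00 | 1.0 | 0 |
| elm | 8.00 | 3.7 | 0.5 |
| elm | 15.0 | 9.2 | 1.3 |
| elm | 25.0 | 15.4 | 1.2 |

(standard deviation of a reading: 0.5 percentage points)

- free catalyst is single-handed; left-handed substrate and right-handed substrate are mirror images of each other, charged as a racemate, each of them at the stated concentration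
- the analysis behind the earlier runs scatters by 0.5 percentage points, standard deviation
- reactions considered so far: reagent + free catalyst + left-handed substrate -> free catalyst + left-handed product; reagent + free catalyst + right-handed substrate -> free catalyst + right-handed product; free catalyst -> spent catalyst A; reagent + free catalyst -> spent catalyst B; precatalyst -> free catalyst

- the flask with the highest share of left-handed product in all that became left-handed product or right-handed product ("all alike" if they lie within 1.5 percentage points) (delta / epsilon / theta / all alike)
- share of left-handed product in all that became left-handed product or right-handed product, delta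
- share of left-handed product in all that became left-handed product or right-handed product, epsilon
- share of left-handed product in all that became left-handed product or right-handed product, theta

Both product-forming steps pass through the same free catalyst and the same reagent, so these concentrations cancel in the ratio of the two rates, leaving, at a given temperature, a constant times [left-handed substrate]/[right-handed substrate]. That constant is the selectivity factor, the left-handed rate over the right-handed rate at equal substrate concentrations.

The reckoning here reads it from the 12 readings of each product, which sum to 61.4 % left-handed and 8.10 % right-handed. This gives a factor of 7.58 as a reading, and a share of 88.3 %.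

The scatter on the right-handed sum is 1.7 percentage points, which places the share between 86.2 % and 90.6 %. That band is wider than the margin of 1.5 points, so the pooled readings do not resolve a spread of that size. The cancellation removes catalyst and reagent but not temperature, and temperature is what differs between delta, epsilon and theta. Summed over its own readings, the ash run at 95 °C reads a share of 87.2 %, above the oak run's 84.6 % and below the elm run's 90.7 %, and those two both stood at 75 °C, so these readings show no trend with temperature. On that reading, and as a judgement, the reckoning commits to one share for the three flasks, all alike, and keeps the temperature schedule off the selectivity wells.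

The forecast also says all alike, but it allows a slight fall with temperature where this reckoning has none: 88 % for delta (84 % to 92 %), 87.5 % for epsilon (83 % to 91.5 %) and 87 % for theta (81 % to 91 %). Its ground is “These act equally on both enantiomers”.

The flasks give 92.1 % for delta, 92.0 % for epsilon and 91.8 % for theta: all alike.

    reagent + free catalyst + left-handed substrate → free catalyst + left-handed product (k = 0.00280 M⁻² min⁻¹, Ea = 81.0 kJ mol⁻¹)
    reagent + free catalyst + right-handed substrate → free catalyst + right-handed product (k = 2.10 × 10⁻⁴ M⁻² min⁻¹, Ea = 85.0 kJ mol⁻¹)
    free catalyst → spent catalyst A (k = 0.00150 min⁻¹, Ea = 129 kJ mol⁻¹)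
    reagent + free catalyst → spent catalyst B (k = 2.50 × 10⁻⁴ M⁻¹ min⁻¹, Ea = 85.0 kJ mol⁻¹)
    precatalyst → free catalyst (k = 0.00140 min⁻¹, Ea = 106 kJ mol⁻¹)
    (constants at 80 °C)

The neighbouring flask is epsilon with 0.46 M of precatalyst in place of 270 mM. Catalyst cancels in the ratio, so the reckoning with 7.58 again gives 88.3 %, unchanged from its figure for epsilon. The neighbour reaches deeper into its left-handed substrate, keeping 76 % of the charge against 84 % in epsilon, and its left-handed product stands at 12.0 % against 7.99 %. Its right-handed product stands at 1.09 %, and its share is 91.6 %.

The earlier runs and the new flask come from a simulation with made-up constants; the scatter is artificial.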